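Late in the noon run, at 90.0 min, you read X at 0.2 % and G at 39.5 %. This noon run is the flask in question, followed so far, and the summer run is the earlier one with less L.

| flask | X | L | temperature | remark | time |
|---|---|---|---|---|---|
| noon | 0.27 M | 3 mM | 25 °C | the very flask that is asked about, followed so far |  |
| summer | 0.27 M | 2 mM | 25 °C | run made earlier |  |
| flask | 0.27 M | 3.0 mM | 25 °C |  | 2.5 h |

| run | time / min | G / % | X / % |
|---|---|---|---|
| noon | 8.00 | 39.3 | 0 |
| noon | 12.0 | 39.5 | 0.4 |
| noon | 20.0 | 40.1 | 0.1 |
| noon | 30.0 | 39.4 | 0 |
| noon | 50.0 | 39.2 | 0 |
| noon | 90.0 | 39.5 | 0.2 |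
| summer | 0.417 | 2.7 | 77.2 |
| summer | 1.33 | 16.4 | 38.6 |
| summer | 2.00 | 23.3 | 22.6 |
| summer | 3.00 | 27.7 | 9.9 |
| summer | 5.00 | 30.3 | 1.7 |
| summer | 6.00 | 31.3 | 1.1 |

(standard deviation of a reading: 0.5 percentage points)

- G, in percent of the X first charged, at 2.5 h
- the remedy with the largest gain of G, or "none" below 2 percentage points (north-west / east / north / south-east / none)
- G present, with what was taken out counted in, in percent of the X first charged, after north
- G present, with what was taken out counted in, in percent of the X first charged, after south-east

- north-west: at 2.5 h raise the temperature by 25 K, then wait 2.5 h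
- east: change nothing and wait 2.5 h more
- north: at 2.5 h add L, 100 % of the amount charged, then wait 2.5 h
- south-east: at 2.5 h take out 90 % of the G then present, then wait 2.5 h

- a species is counted by the X in it: one D counts as two
- removed G is counted in
- steps thought possible: X + Z -> Z + G; X -> E; 2 X -> D; L -> Z
- additions bring no volume worth counting

The two late readings seem not to go together: X is down to 0.2 %, yet together they account for 39.7 % of the charge, and G already read 39.3 % at 8.00 min. The summer run clears this up. At 1.33 min its X and G already add up to 55.0 %, so X was leaving by another road while G was being made, and that road is on the list as E and D.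

So freeze the catalyst. If its working amount stays proportional to the L charged and the loss is first order in X, X divides between the two roads in a fixed ratio, whatever the amount of X. You can call this the split, a selectivity factor: final G over the X not in G, per amount of L charged. The noon reading gives 0.218 mM⁻¹.

Try the split on the summer run, with its 2 mM of L. It gives 30.4 % G, and the last reading there is 31.3 %, with a scatter of 0.5 percentage points.

In the listed steps G comes from X, so a remedy can gain at most the X left. That reading of 0.2 % lies inside the scatter. Even if you take it at face value, the split reckons that adding L as in north turns it into about 0.11 points of G, under the mark of 2 points. My own reckoning therefore keeps G near 39.5 % at 2.5 h and after each remedy.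

The forecast gave 39.5 % now, none as the best remedy, and 39.5 % and 39.5 % after north and south-east, on the ground that “Nothing is left for any remedy to convert”. The flask gives 39.6 %, none, 39.6 % and 39.6 %.

    X + Z → Z + G (k = 2.70 M⁻¹ s⁻¹, Ea = 46.0 kJ mol⁻¹)
    X → E (k = 0.00840 s⁻¹, Ea = 81.0 kJ mol⁻¹)
    2 X → D (k = 2.60 × 10⁻⁵ M⁻¹ s⁻¹, Ea = 63.0 kJ mol⁻¹)
    L → Z (k = 0.0320 s⁻¹, Ea = 86.0 kJ mol⁻¹)
    (constants at 25 °C)

At 150 min X stands at 0 % of its charge, while Z stands at 100 % of the catalyst charged. Read from the flask's own G, the split is 0.219 mM⁻¹. Carried to the neighbour flask with 5.10 mM of L, the noon split gives 52.6 % G, and that neighbour flask holds 50.7 %.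

(The data were generated by integration for an exercise; scatter was added.)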